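**Retrosynthetic overview**
1. Target 22 ⇐ bis-TBS ether 21 ⇐ keto acid 18: a one-pot epoxidation / epoxide-opening lactonisation with angeloyl transfer makes the C5–O and C6–O bonds, closes the γ-lactone and installs the angelate.
2. 18 ⇐ allylic propanoate 13 by Ireland–Claisen rearrangement (C7–C11 bond; sets C7 and C11), then oxidative unmasking of the C2 ketone.
3. 13 ⇐ enone 11 by 1,2-reduction/acylation; the C5 carbinol relays chirality to C7.
4. 11 ⇐ α′-silyloxy enone 5 + aldehyde 8 by aldol addition (C1–C2 bond, quaternary C1); 8 comes from methyl (R)-3-hydroxybutanoate (C4).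
5. 5 ⇐ cyclohepta-2,6-dienone 2 (asymmetric conjugate methylation sets C10; Rubottom oxidation makes C1–O) ⇐ cycloheptanone. The seven-membered ring is bought; the lactone is the only ring formed, and it is formed last.

**Convention used in all names:** ring C1(OH)–C5(OAng)–C6(O-lactone)–C7–C8–C9–C10(CH3 = C14); side chain C2(=O)–C3–C4(OH)–C15; lactone C11(CH3 = C13)–C12(=O). α is the ring face carrying the C10 methyl, β the other face. The target is (1S,4R,5S,6R,7S,10S,11R).

Step 1
Reactants: 1 cycloheptanone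
Product: 2 cyclohepta-2,6-dien-1-one
Conditions: IBX (3 equiv), PhF/DMSO (2:1), 70 °C
Reagents that add atoms: none
Why: IBX-mediated α,β-dehydrogenation of the ketone, run twice in one pot and stopped at the cross-conjugated dienone by stoichiometry and temperature; no stereocentre is formed.

Step 2
Reactants: 2 cyclohepta-2,6-dien-1-one
Product: 5 (6S,7R)-7-(tert-butyldimethylsilyloxy)-6-methylcyclohept-2-en-1-one, via methylzinc dienolate 3 (not isolated), via TBS dienol ether 4 (not isolated)
Conditions: Me2Zn (1.3 equiv), Cu(OTf)2 (2 mol %), (S,R,R)-binaphthyl bis(1-phenylethyl)phosphoramidite (4 mol %; ligand antipode chosen for the (S)-methyl centre), PhMe, −25 °C; TBSOTf, −25 → 0 °C; alumina plug; mCPBA, CH2Cl2, −20 °C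
Reagents that add atoms: dimethylzinc, C[Zn]C; tert-butyldimethylsilyl triflate, CC(C)(C)[Si](C)(C)OS(=O)(=O)C(F)(F)F; mCPBA, OOC(=O)c1cccc(Cl)c1
Why: Cu-catalysed asymmetric conjugate addition desymmetrises the dienone under ligand control (sets C10), the zinc enolate is silylated regiospecifically, and Rubottom oxidation attacks the electron-rich enol-ether terminus anti to the methyl to give the α′-silyloxy enone (the C1 configuration is erased in step 5).

Step 3
Reactants: 6 methyl (R)-3-hydroxybutanoate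
Product: 7 methyl (R)-3-(tert-butyldimethylsilyloxy)butanoate
Conditions: TBSCl, imidazole, DMF, rt
Reagents that add atoms: tert-butyldimethylsilyl chloride, CC(C)(C)[Si](C)(C)Cl
Why: Standard silylation of the secondary alcohol; the (R) centre (future C4) is not touched.

Step 4
Reactants: 7 methyl (R)-3-(tert-butyldimethylsilyloxy)butanoate
Product: 8 (R)-3-(tert-butyldimethylsilyloxy)butanal
Conditions: DIBAL-H (1.05 equiv), CH2Cl2, −78 °C; Rochelle salt
Reagents that add atoms: none
Why: Low-temperature DIBAL-H half-reduction of the ester stops at the aldehyde after work-up and leaves the stereocentre untouched.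

Step 5
Reactants: 5 (6S,7R)-7-(tert-butyldimethylsilyloxy)-6-methylcyclohept-2-en-1-one; 8 (R)-3-(tert-butyldimethylsilyloxy)butanal
Product: 11 bis-silyl aldol enone, via lithium enolate 9 (not isolated), via lithium aldolate 10 (not isolated)
Conditions: LDA (1.1 equiv), THF, −78 °C; 8, −78 °C; TESOTf (1.3 equiv), −78 → −40 °C
Reagents that add atoms: triethylsilyl triflate, CC[Si](CC)(CC)OS(=O)(=O)C(F)(F)F
Why: Directed aldol addition (Zimmerman–Traxler) of the tetrasubstituted α-silyloxy lithium enolate, in which A(1,2) strain holds the C10 methyl pseudo-axial so the aldehyde adds to the opposite (β) face and fixes the quaternary C1 with OTBS cis to the methyl; the aldolate is capped in situ as the TES ether (C2 drawn as the expected major S epimer; both epimers converge in step 8).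

Step 6
Reactants: 11 bis-silyl aldol enone
Product: 13 5α-allylic propanoate, via aluminium alkoxide 12 (not isolated)
Conditions: DIBAL-H (1.2 equiv), CH2Cl2, −78 °C; pyridine, DMAP, (EtCO)2O, −78 °C → rt; Rochelle salt
Reagents that add atoms: propanoic anhydride, CCC(=O)OC(=O)CC
Why: 1,2-Reduction of the enone by DIBAL-H anti to the pseudo-axial 1α-silyloxy group (polar Felkin–Anh) gives the 5α-alkoxide, which is acylated in the same flask (reductive acylation).

Step 7
Reactants: 13 5α-allylic propanoate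
Product: 16 γ,δ-unsaturated acid, via silyl ketene acetal 14 (not isolated), via trimethylsilyl ester 15 (not isolated)
Conditions: TMSCl (5 equiv), LDA (1.5 equiv), THF, −78 °C (in situ quench) → 50 °C; aq. citric acid
Reagents that add atoms: none
Why: Ireland–Claisen [3,3] rearrangement, in which suprafacial transfer from the 5α-oxygen places C11 on the α-face of C7 (sets C7) and the (E)-silyl ketene acetal, reacting through the boat transition state that the 1α-OTBS group enforces, sets C11 as R.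

Step 8
Reactants: 16 γ,δ-unsaturated acid
Product: 18 keto acid, via secondary alcohol 17 (not isolated)
Conditions: IBX (3 equiv), DMSO, rt
Reagents that add atoms: none
Why: IBX in DMSO cleaves the secondary TES ether and oxidises the freed carbinol to the C2 ketone (oxidative desilylation) while the two TBS ethers, the acid and the alkene are inert; no stereocentre is formed.

Step 9
Reactants: 18 keto acid
Product: 21 bis-TBS angeloyloxy lactone, via mixed anhydride 19 (not isolated), via epoxy anhydride 20 (not isolated)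
Conditions: angelic anhydride (3 equiv), Sc(OTf)3 (5 mol %), CH2Cl2, 0 °C; DMDO (1.3 equiv, acetone), −40 → 0 °C
Reagents that add atoms: angelic anhydride, C/C=C(/C)C(=O)OC(=O)C(/C)=C\C; dimethyldioxirane, CC1(C)OO1
Why: Proposed new method: acyl-shuttling oxy-lactonisation, in which the acid is first parked as its mixed anhydride with angelic acid (Sc(OTf)3-promoted anhydride exchange), DMDO epoxidises C5=C6 on the β-face (anti to the allylic 1α-OTBS and the 7α side chain), and the Lewis-acid-activated epoxide is opened at C6 with inversion by the proximal anhydride carbonyl oxygen (5-exo) to give a 2-acyloxy-oxolanylium ion that passes its angeloyl group to the freed 5β-alkoxide, so the cis-fused lactone (C6–O α) and the 5β-angelate trans to it form in one operation without intermolecular acylation of the neopentyl C5–OH and without a cation at C5 next to the C1 carbinol; the closest known reactions are acid-catalysed lactonisation of γ,δ-epoxy acids and Lewis-acid opening of epoxides by anhydrides to 1,2-diesters.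

Step 10
Reactants: 21 bis-TBS angeloyloxy lactone
Product: 22 target
Conditions: HF·pyridine, THF/pyridine, 0 °C → rt
Reagents that add atoms: none
Why: Fluoride-mediated desilylation removes both TBS ethers under mildly acidic conditions that leave the angelate geometry, the lactone and the β-hydroxy ketone intact.

**Compound list**
1 | cycloheptanone | O=C1CCCCCC1 | starting material
2 | cyclohepta-2,6-dien-1-one | O=C1C=CCCC=C1 | intermediate
3 | methylzinc dienolate of (S)-6-methylcyclohept-2-en-1-one (Zn–O on C5; C1=C5 and C6=C7; 10α-Me) | C[C@H]1CCC=CC(O[Zn]C)=C1 | intermediate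
4 | (S)-2-(tert-butyldimethylsilyloxy)-7-methylcyclohepta-1,3-diene (TBS dienol ether) | C[C@H]1CCC=CC(O[Si](C)(C)C(C)(C)C)=C1 | intermediate
5 | (6S,7R)-7-(tert-butyldimethylsilyloxy)-6-methylcyclohept-2-en-1-one (C5 ketone, Δ6, 1β-OTBS trans to 10α-Me) | O=C1C=CCC[C@H](C)[C@H]1O[Si](C)(C)C(C)(C)C | intermediate
6 | methyl (R)-3-hydroxybutanoate | C[C@@H](O)CC(=O)OC | starting material
7 | methyl (R)-3-(tert-butyldimethylsilyloxy)butanoate | C[C@@H](O[Si](C)(C)C(C)(C)C)CC(=O)OC | intermediate
8 | (R)-3-(tert-butyldimethylsilyloxy)butanal | C[C@@H](O[Si](C)(C)C(C)(C)C)CC=O | intermediate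
9 | lithium enolate of 5 (C1=C5, O–Li on C5, 1-OTBS, 10α-Me) | [Li]OC1=C(O[Si](C)(C)C(C)(C)C)[C@@H](C)CCC=C1 | intermediate
10 | lithium aldolate: C5 ketone, Δ6, 1α-OTBS, 1β-[(1S,3R)-1-lithiooxy-3-(TBS-oxy)butyl], 10α-Me | O=C1C=CCC[C@H](C)[C@@]1(O[Si](C)(C)C(C)(C)C)[C@@H](O[Li])C[C@@H](C)O[Si](C)(C)C(C)(C)C | intermediate
11 | bis-silyl aldol enone: C5 ketone, Δ6, 1α-OTBS, 1β-[(1S,3R)-1-(TES-oxy)-3-(TBS-oxy)butyl], 10α-Me | O=C1C=CCC[C@H](C)[C@@]1(O[Si](C)(C)C(C)(C)C)[C@@H](O[Si](CC)(CC)CC)C[C@@H](C)O[Si](C)(C)C(C)(C)C | intermediate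
12 | diisobutylaluminium 5α-alkoxide from 11 (Δ6; other groups as in 11) | CC(C)C[Al](CC(C)C)O[C@@H]1C=CCC[C@H](C)[C@@]1(O[Si](C)(C)C(C)(C)C)[C@@H](O[Si](CC)(CC)CC)C[C@@H](C)O[Si](C)(C)C(C)(C)C | intermediate
13 | 5α-propanoyloxy Δ6-ene (allylic propanoate; other groups as in 11) | CCC(=O)O[C@@H]1C=CCC[C@H](C)[C@@]1(O[Si](C)(C)C(C)(C)C)[C@@H](O[Si](CC)(CC)CC)C[C@@H](C)O[Si](C)(C)C(C)(C)C | intermediate
14 | (E)-O-trimethylsilyl ketene acetal of 13 (CH3 cis to the allylic oxygen) | C/C=C(/O[Si](C)(C)C)O[C@@H]1C=CCC[C@H](C)[C@@]1(O[Si](C)(C)C(C)(C)C)[C@@H](O[Si](CC)(CC)CC)C[C@@H](C)O[Si](C)(C)C(C)(C)C | intermediate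
15 | trimethylsilyl ester of 16 | C[Si](C)(C)OC(=O)[C@H](C)[C@H]1C=C[C@](O[Si](C)(C)C(C)(C)C)([C@@H](O[Si](CC)(CC)CC)C[C@@H](C)O[Si](C)(C)C(C)(C)C)[C@@H](C)CC1 | intermediate
16 | γ,δ-unsaturated acid: Δ5-ene, 7α-[(1R)-1-carboxyethyl], 1α-OTBS, 1β-[(1S,3R)-1-(TES-oxy)-3-(TBS-oxy)butyl], 10α-Me | OC(=O)[C@H](C)[C@H]1C=C[C@](O[Si](C)(C)C(C)(C)C)([C@@H](O[Si](CC)(CC)CC)C[C@@H](C)O[Si](C)(C)C(C)(C)C)[C@@H](C)CC1 | intermediate
17 | as 16 with free C2 hydroxyl (secondary alcohol) | OC(=O)[C@H](C)[C@H]1C=C[C@](O[Si](C)(C)C(C)(C)C)([C@@H](O)C[C@@H](C)O[Si](C)(C)C(C)(C)C)[C@@H](C)CC1 | intermediate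
18 | keto acid: Δ5-ene, 7α-[(1R)-1-carboxyethyl], 1α-OTBS, 1β-[(R)-3-(TBS-oxy)butanoyl], 10α-Me | OC(=O)[C@H](C)[C@H]1C=C[C@](O[Si](C)(C)C(C)(C)C)(C(=O)C[C@@H](C)O[Si](C)(C)C(C)(C)C)[C@@H](C)CC1 | intermediate
19 | mixed anhydride of 18 with angelic acid | C/C=C(/C)C(=O)OC(=O)[C@H](C)[C@H]1C=C[C@](O[Si](C)(C)C(C)(C)C)(C(=O)C[C@@H](C)O[Si](C)(C)C(C)(C)C)[C@@H](C)CC1 | intermediate
20 | 5β,6β-epoxide of mixed anhydride 19 | C/C=C(/C)C(=O)OC(=O)[C@H](C)[C@H]1[C@@H]2O[C@@H]2[C@](O[Si](C)(C)C(C)(C)C)(C(=O)C[C@@H](C)O[Si](C)(C)C(C)(C)C)[C@@H](C)CC1 | intermediate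
21 | 1,4-bis-O-TBS ether of the target (5β-angeloyloxy, cis-fused 12,6-lactone with 6α-O and 7α-C11, 11R, 10α-Me, 1α-OTBS) | C/C=C(/C)C(=O)O[C@H]1[C@@H]2OC(=O)[C@H](C)[C@@H]2CC[C@H](C)[C@@]1(O[Si](C)(C)C(C)(C)C)C(=O)C[C@@H](C)O[Si](C)(C)C(C)(C)C | intermediate
22 | (1S,4R,5S,6R,7S,10S,11R)-5-angeloyloxy-1,4-dihydroxy-2-oxo-4,5-secoguaian-12,6-olide (CNP0321985.1) | C/C=C(/C)C(=O)O[C@H]1[C@@H]2OC(=O)[C@H](C)[C@@H]2CC[C@H](C)[C@@]1(O)C(=O)C[C@@H](C)O | target

**Step count and risks**

Total steps: 10. Longest linear sequence: 8 (1 → 2 → 5 → 11 → 13 → 16 → 18 → 21 → 22; steps 3 and 4 are a two-step side branch).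

Most likely to fail:

Step 9 (the proposed new step). The risks are β-face selectivity of the epoxidation, Lewis-acid rearrangement of the epoxide before the anhydride carbonyl closes, and angelate-to-tiglate isomerisation. The fallback uses known chemistry and sets out from 18. mCPBA in CH2Cl2 at 0 °C gives the 5β,6β-epoxy acid F1. Catalytic CSA then triggers the classical 5-exo epoxide-opening lactonisation to the 5β-hydroxy lactone F2. F2 is esterified in a separate Yamaguchi step (angelic acid, 2,4,6-trichlorobenzoyl chloride, Et3N, then DMAP, toluene), which returns to the route at 21.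

Step 5. The risks are slow or misdirected deprotonation of the hindered α′-C–H and retro-aldol before silylation. The fallback sets out from 5. Soft enolisation (TMSOTf, Et3N, CH2Cl2) gives the bis-silyl enediol ether F3. A Mukaiyama aldol addition of F3 to 8 (BF3·OEt2, CH2Cl2, −78 °C), again anti to the C10 methyl, gives the β-hydroxy ketone F4. Silylation (TESOTf, 2,6-lutidine) returns to the route at 11.

Step 6. The risks are the facial selectivity of hydride delivery and sluggish acylation of the hindered aluminium alkoxide. The fallback sets out from 11 and replaces substrate control by reagent control. (S)-Me-CBS with catecholborane (toluene, −78 °C) delivers hydride to the β-face, with the quaternary C1 acting as the large group, and the allylic alcohol F5 is isolated. Acylation with propanoyl chloride, pyridine and DMAP returns to the route at 13.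

Further compounds
F1 | step 9 | 5β,6β-epoxy acid (epoxide of 18) | OC(=O)[C@H](C)[C@H]1[C@@H]2O[C@@H]2[C@](O[Si](C)(C)C(C)(C)C)(C(=O)C[C@@H](C)O[Si](C)(C)C(C)(C)C)[C@@H](C)CC1
F2 | step 9 | 5β-hydroxy lactone (21 with OH in place of the angelate) | O[C@H]1[C@@H]2OC(=O)[C@H](C)[C@@H]2CC[C@H](C)[C@@]1(O[Si](C)(C)C(C)(C)C)C(=O)C[C@@H](C)O[Si](C)(C)C(C)(C)C
F3 | step 5 | bis-silyl enediol ether of 5 (C5–OTMS, C1–OTBS, C1=C5, Δ6) | C[Si](C)(C)OC1=C(O[Si](C)(C)C(C)(C)C)[C@@H](C)CCC=C1
F4 | step 5 | β-hydroxy ketone (11 with free C2 hydroxyl) | O=C1C=CCC[C@H](C)[C@@]1(O[Si](C)(C)C(C)(C)C)[C@@H](O)C[C@@H](C)O[Si](C)(C)C(C)(C)C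
F5 | step 6 | 5α-allylic alcohol (13 without the propanoyl group) | O[C@@H]1C=CCC[C@H](C)[C@@]1(O[Si](C)(C)C(C)(C)C)[C@@H](O[Si](CC)(CC)CC)C[C@@H](C)O[Si](C)(C)C(C)(C)C
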